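**Retrosynthetic overview**
1. The target is reached from the silyl ether ketal 19 by late functional-group work only: C9 ketal hydrolysis, C10 chlorination through the silyl enol ether, C10 selenenylation with selenoxide elimination to the C10=C11 chloroenone, and desilylation.
2. The strategy rests on the tertiary carbinol C12 of the five-membered ring C8–C9–C10–C11–C12 being bonded directly to the alkylidene carbon C8. Cutting C8–C12 gives a C7≡C8 alkyne and a C12 ketone joined through C9–C10–C11, so that the ring, the C12 stereocentre and the 7Z alkene all come from one reductive alkyne–ketone closure of enynone 18.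
3. Enynone 18 comes from a Sonogashira coupling (C6–C7) of vinyl iodide 16 with a terminal alkyne. Its C12 ketone is a 1,3-dithiane linchpin alkylated at C13 (allylic bromide 7) and at C11 (iodide 5). The alkyne is carried as its trimethylsilyl derivative through the carbanion steps, because a free terminal alkyne would quench the dithiane anion.
4. The molecule has one ring; it is formed in step 11.

Key step: step 11

Remark on numbering: prostanoid numbering is used throughout (C1 = ester carbon, C8–C12 = ring, C20 = terminal methyl).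
Assumption: the (S)-configured P-chiral ligand is taken to deliver the required C12 configuration; the sense of induction is to be confirmed on the first run, and the (R)-ligand is used if the opposite carbinol results.
Remark on handling: from 19 onward the 7Z dienyl and dienone compounds are kept from light.

**Step 1**
Reactants: 1 3-chloropropanoyl chloride; 2 bis(trimethylsilyl)acetylene
Product: 3 5-chloro-1-(trimethylsilyl)pent-1-yn-3-one
Conditions: AlCl3, CH2Cl2, 0 °C
Reagents that add atoms: none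
Why: Friedel–Crafts-type acylative ipso-desilylation of the bis-silyl alkyne by the AlCl3-activated acid chloride should stop at the mono-acylated ynone, because the product alkyne is deactivated.

**Step 2**
Reactants: 3 5-chloro-1-(trimethylsilyl)pent-1-yn-3-one
Product: 4 2-(2-chloroethyl)-2-[(trimethylsilyl)ethynyl]-1,3-dioxolane
Conditions: HOCH2CH2OH, p-TsOH (cat.), benzene, reflux, Dean–Stark
Reagents that add atoms: ethane-1,2-diol, OCCO
Why: Acid-catalysed ketalization with azeotropic removal of water should proceed because the silyl cap shields the ynone β-carbon from conjugate addition of the diol and the β-chloride is stable to acid.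

**Step 3**
Reactants: 4 2-(2-chloroethyl)-2-[(trimethylsilyl)ethynyl]-1,3-dioxolane
Product: 5 2-(2-iodoethyl)-2-[(trimethylsilyl)ethynyl]-1,3-dioxolane
Conditions: NaI, NaHCO3 (cat.), acetone, reflux
Reagents that add atoms: sodium iodide, [Na+].[I-]
Why: Finkelstein halide exchange (SN2 at the primary carbon) is driven by precipitation of NaCl and gives the more reactive alkylating agent.

**Step 4**
Reactants: 6 (2Z)-oct-2-en-1-ol
Product: 7 (2Z)-1-bromooct-2-ene
Conditions: CBr4, PPh3, CH2Cl2, 0 °C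
Reagents that add atoms: carbon tetrabromide, BrC(Br)(Br)Br
Why: Appel bromination of the primary allylic alcohol goes by SN2 on the alkoxyphosphonium ion under neutral conditions, so neither allylic transposition nor loss of the Z geometry is expected.

**Step 5**
Reactants: 8 1,3-dithiane; 7 (2Z)-1-bromooct-2-ene
Product: 10 2-[(2Z)-oct-2-en-1-yl]-1,3-dithiane, via 2-lithio-1,3-dithiane 9 (not isolated)
Conditions: n-BuLi, THF, −30 °C; then 7, −78 °C → 0 °C
Reagents that add atoms: none
Why: Corey–Seebach umpolung: the soft dithiane anion alkylates the primary allylic bromide at the α-carbon by SN2, with the Z alkene retained, and this forms C12–C13.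

**Step 6**
Reactants: 10 2-[(2Z)-oct-2-en-1-yl]-1,3-dithiane; 5 2-(2-iodoethyl)-2-[(trimethylsilyl)ethynyl]-1,3-dioxolane
Product: 12 2-[(2Z)-oct-2-en-1-yl]-2-(2-{2-[(trimethylsilyl)ethynyl]-1,3-dioxolan-2-yl}ethyl)-1,3-dithiane, via lithiated dithiane 11 (not isolated)
Conditions: n-BuLi, THF, −25 °C; then 5, DMPU, −78 °C → 0 °C
Reagents that add atoms: none
Why: Second Corey–Seebach alkylation: the C–H between the two sulfur atoms is far more acidic than the allylic C–H, the primary iodide reacts by SN2 to form C11–C12, and the silyl cap keeps the alkyne from protonating the carbanion.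

**Step 7**
Reactants: 12 2-[(2Z)-oct-2-en-1-yl]-2-(2-{2-[(trimethylsilyl)ethynyl]-1,3-dioxolan-2-yl}ethyl)-1,3-dithiane
Product: 13 2-[2-(2-ethynyl-1,3-dioxolan-2-yl)ethyl]-2-[(2Z)-oct-2-en-1-yl]-1,3-dithiane
Conditions: K2CO3, MeOH, rt
Reagents that add atoms: none
Why: Base-catalysed methanolysis of the C(sp)–Si bond (protodesilylation) frees the terminal alkyne and leaves the thioacetal and ketal untouched.

**Step 8**
Reactants: 14 methyl hex-5-ynoate
Product: 16 methyl (5E)-6-iodohex-5-enoate, via vinylzirconocene 15 (not isolated)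
Conditions: Cp2Zr(H)Cl, THF, rt, dark; then I2, 0 °C
Reagents that add atoms: iodine, II
Why: Hydrozirconation of the terminal alkyne (syn, zirconium at the terminus) followed by iodinolysis with retention gives the E vinyl iodide, the ester being much slower to react with the zirconium hydride than the alkyne.

**Step 9**
Reactants: 13 2-[2-(2-ethynyl-1,3-dioxolan-2-yl)ethyl]-2-[(2Z)-oct-2-en-1-yl]-1,3-dithiane; 16 methyl (5E)-6-iodohex-5-enoate
Product: 17 methyl (5E)-8-[2-(2-{2-[(2Z)-oct-2-en-1-yl]-1,3-dithian-2-yl}ethyl)-1,3-dioxolan-2-yl]oct-5-en-7-ynoate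
Conditions: Pd(PPh3)2Cl2 (cat.), CuI (cat.), Et3N, THF, rt, degassed
Reagents that add atoms: none
Why: Sonogashira coupling of the terminal alkyne with the vinyl iodide forms C6–C7 with retention of the E geometry, and it is run while C12 is still a thioacetal so that no base-sensitive skipped enone is exposed to the amine.

**Step 10**
Reactants: 17 methyl (5E)-8-[2-(2-{2-[(2Z)-oct-2-en-1-yl]-1,3-dithian-2-yl}ethyl)-1,3-dioxolan-2-yl]oct-5-en-7-ynoate
Product: 18 methyl (5E,14Z)-9,9-(ethylenedioxy)-12-oxoicosa-5,14-dien-7-ynoate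
Conditions: MeI, CaCO3, MeCN/H2O (9:1), 40 °C
Reagents that add atoms: water, O
Why: Alkylative thioacetal hydrolysis (S-methylation, then hydrolysis of the sulfonium ion) is non-oxidative and buffered by CaCO3, so the enyne, the propargylic ketal and the β,γ-unsaturated ketone should survive without migration of the C14=C15 alkene.

**Step 11**
Reactants: 18 methyl (5E,14Z)-9,9-(ethylenedioxy)-12-oxoicosa-5,14-dien-7-ynoate
Product: 19 methyl (5E,7Z,14Z)-9,9-(ethylenedioxy)-12-[(triethylsilyl)oxy]prosta-5,7,14-trien-1-oate, C12 configured as in the target (descriptor 12S here)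
Conditions: Ni(cod)2 (10 mol %), (S)-AntPhos [(S)-4-(anthracen-9-yl)-3-tert-butyl-2,3-dihydro-1,3-benzoxaphosphole] (10 mol %), Et3SiH (3 equiv), dioxane, rt
Reagents that add atoms: triethylsilane, CC[SiH](CC)CC
Why: Zerovalent nickel carrying the P-chiral monophosphine binds the C7≡C8 alkyne and the C12 carbonyl and undergoes oxidative cyclization to an oxanickelacyclopentene (Ni–C7, C8–C12, Ni–O); σ-bond metathesis of Ni–O with Et3SiH silylates the alkoxide, and C–H reductive elimination at C7 with retention releases 19 and zerovalent nickel. The closest known reaction type is the nickel-catalysed enantioselective reductive cyclization of alkynones with silanes to five-membered cyclic tertiary allylic silyl ethers bearing an exocyclic alkene. The cyclopentane closes in the 5-exo-dig mode with respect to the alkyne (C8 in the ring, C7 exocyclic); the three-atom tether C9–C10–C11 fixes this regiochemistry, which is also the one a conjugated enyne prefers (C–C bond at the alkyne carbon remote from the alkene). The C12 stereocentre is set by the ligand, which selects the ketone enantioface during oxidative cyclization. The 7Z geometry follows from the syn addition, hydrogen ending cis to C12 and C6 cis to C9. The step needs alkyne–ketone coupling to win over ketone hydrosilylation, enyne oligomerization and nickel hydride migration of the C14=C15 alkene; the C9 ketal removes ynone reactivity and the intramolecular five-membered closure should be fast.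

**Step 12**
Reactants: 19 methyl (5E,7Z,14Z)-9,9-(ethylenedioxy)-12-[(triethylsilyl)oxy]prosta-5,7,14-trien-1-oate
Product: 20 methyl (5E,7Z,14Z)-9-oxo-12-[(triethylsilyl)oxy]prosta-5,7,14-trien-1-oate (descriptor 12S)
Conditions: PPTS (cat.), acetone/H2O (10:1), rt
Reagents that add atoms: water, O
Why: Acid-catalysed hydrolysis of the ketal is easy here because the oxocarbenium ion is stabilized by the C7=C8–C5=C6 diene, while the hindered tertiary triethylsilyl ether should resist the weak acid.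

**Step 13**
Reactants: 20 methyl (5E,7Z,14Z)-9-oxo-12-[(triethylsilyl)oxy]prosta-5,7,14-trien-1-oate
Product: 23 methyl (5E,7Z,14Z)-10-chloro-9-oxo-12-[(triethylsilyl)oxy]prosta-5,7,14-trien-1-oate (descriptor 12R; both C10 epimers), via lithium enolate 21 (not isolated), via trimethylsilyl enol ether 22 (not isolated)
Conditions: LiN(SiMe3)2 (1.1 equiv), THF, −78 °C; TMSCl; concentrate; then NCS, THF, 0 °C
Reagents that add atoms: N-chlorosuccinimide, ClN1C(=O)CCC1=O
Why: Kinetic deprotonation can only occur at C10 on the ketone (C8 carries no hydrogen, the ester is far less acidic), and electrophilic chlorination of the resulting 2-silyloxydiene by NCS takes place at the enol ether terminus C10; the C10 configuration is irrelevant because C10 later becomes sp2.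

**Step 14**
Reactants: 23 methyl (5E,7Z,14Z)-10-chloro-9-oxo-12-[(triethylsilyl)oxy]prosta-5,7,14-trien-1-oate
Product: 25 methyl (5E,7Z,14Z)-10-chloro-9-oxo-10-(phenylselanyl)-12-[(triethylsilyl)oxy]prosta-5,7,14-trien-1-oate (descriptor 12R; both C10 epimers), via lithium chloroenolate 24 (not isolated)
Conditions: LiN(SiMe3)2 (1.05 equiv), THF, −78 °C; then PhSeCl, −78 °C
Reagents that add atoms: benzeneselenenyl chloride, Cl[Se]c1ccccc1
Why: Enolate selenenylation: the remaining C10 hydrogen is the only α-hydrogen and is acidified by chlorine, no Favorskii pathway is open because C8 has no hydrogen, and the enolate is trapped on carbon by PhSeCl at low temperature.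

**Step 15**
Reactants: 25 methyl (5E,7Z,14Z)-10-chloro-9-oxo-10-(phenylselanyl)-12-[(triethylsilyl)oxy]prosta-5,7,14-trien-1-oate
Product: 27 methyl (5E,7Z,12R,14Z)-10-chloro-9-oxo-12-[(triethylsilyl)oxy]prosta-5,7,10,14-tetraen-1-oate, via selenoxide 26 (not isolated)
Conditions: H2O2 (30 %, 3 equiv), pyridine, CH2Cl2, 0 °C → rt
Reagents that add atoms: none
Why: Selenide oxidation followed by syn selenoxide elimination can only go toward C11 (the sole β-hydrogens; either C10 epimer has one syn), which gives the C10=C11 chloroenone, while pyridine and excess oxidant keep selenenic acid from adding to the alkenes.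

**Step 16**
Reactants: 27 methyl (5E,7Z,12R,14Z)-10-chloro-9-oxo-12-[(triethylsilyl)oxy]prosta-5,7,10,14-tetraen-1-oate
Product: 28 methyl (5E,7Z,12R,14Z)-10-chloro-12-hydroxy-9-oxoprosta-5,7,10,14-tetraen-1-oate (target)
Conditions: HF·pyridine, pyridine, THF, 0 °C
Reagents that add atoms: none
Why: Fluoride-mediated desilylation under buffered, weakly acidic conditions frees the tertiary alcohol without the basic conditions that would attack the cross-conjugated dienone or trigger vinylogous retro-aldol cleavage.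

**Compound list**
1 | 3-chloropropanoyl chloride | ClCCC(=O)Cl | starting material
2 | bis(trimethylsilyl)acetylene | C[Si](C)(C)C#C[Si](C)(C)C | starting material
3 | 5-chloro-1-(trimethylsilyl)pent-1-yn-3-one | C[Si](C)(C)C#CC(=O)CCCl | intermediate
4 | 2-(2-chloroethyl)-2-[(trimethylsilyl)ethynyl]-1,3-dioxolane | ClCCC1(OCCO1)C#C[Si](C)(C)C | intermediate
5 | 2-(2-iodoethyl)-2-[(trimethylsilyl)ethynyl]-1,3-dioxolane | ICCC1(OCCO1)C#C[Si](C)(C)C | intermediate
6 | (2Z)-oct-2-en-1-ol | CCCCC/C=C\CO | starting material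
7 | (2Z)-1-bromooct-2-ene | CCCCC/C=C\CBr | intermediate
8 | 1,3-dithiane | C1CSCSC1 | starting material
9 | 2-lithio-1,3-dithiane | [Li]C1SCCCS1 | intermediate
10 | 2-[(2Z)-oct-2-en-1-yl]-1,3-dithiane | CCCCC/C=C\CC1SCCCS1 | intermediate
11 | 2-lithio-2-[(2Z)-oct-2-en-1-yl]-1,3-dithiane | CCCCC/C=C\CC1([Li])SCCCS1 | intermediate
12 | 2-[(2Z)-oct-2-en-1-yl]-2-(2-{2-[(trimethylsilyl)ethynyl]-1,3-dioxolan-2-yl}ethyl)-1,3-dithiane | CCCCC/C=C\CC1(CCC2(OCCO2)C#C[Si](C)(C)C)SCCCS1 | intermediate
13 | 2-[2-(2-ethynyl-1,3-dioxolan-2-yl)ethyl]-2-[(2Z)-oct-2-en-1-yl]-1,3-dithiane | CCCCC/C=C\CC1(CCC2(OCCO2)C#C)SCCCS1 | intermediate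
14 | methyl hex-5-ynoate | COC(=O)CCCC#C | starting material
15 | methyl (5E)-6-[chlorobis(cyclopentadienyl)zirconio]hex-5-enoate | COC(=O)CCC/C=C/[Zr](Cl)(C1C=CC=C1)C1C=CC=C1 | intermediate
16 | methyl (5E)-6-iodohex-5-enoate | COC(=O)CCC/C=C/I | intermediate
17 | methyl (5E)-8-[2-(2-{2-[(2Z)-oct-2-en-1-yl]-1,3-dithian-2-yl}ethyl)-1,3-dioxolan-2-yl]oct-5-en-7-ynoate | CCCCC/C=C\CC1(CCC2(OCCO2)C#C/C=C/CCCC(=O)OC)SCCCS1 | intermediate
18 | methyl (5E,14Z)-9,9-(ethylenedioxy)-12-oxoicosa-5,14-dien-7-ynoate | CCCCC/C=C\CC(=O)CCC1(OCCO1)C#C/C=C/CCCC(=O)OC | intermediate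
19 | methyl (5E,7Z,14Z)-9,9-(ethylenedioxy)-12-[(triethylsilyl)oxy]prosta-5,7,14-trien-1-oate, C12 as in the target (12S) | CCCCC/C=C\C[C@@]1(O[Si](CC)(CC)CC)CCC2(OCCO2)/C1=C\C=C\CCCC(=O)OC | intermediate
20 | methyl (5E,7Z,14Z)-9-oxo-12-[(triethylsilyl)oxy]prosta-5,7,14-trien-1-oate, C12 as in the target (12S) | CCCCC/C=C\C[C@@]1(O[Si](CC)(CC)CC)CCC(=O)/C1=C\C=C\CCCC(=O)OC | intermediate
21 | lithium C9–C10 enolate of 20 | CCCCC/C=C\C[C@@]1(O[Si](CC)(CC)CC)CC=C(O[Li])/C1=C\C=C\CCCC(=O)OC | intermediate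
22 | methyl (5E,7Z,14Z)-12-[(triethylsilyl)oxy]-9-[(trimethylsilyl)oxy]prosta-5,7,9,14-tetraen-1-oate, C12 as in the target (12R) | CCCCC/C=C\C[C@@]1(O[Si](CC)(CC)CC)CC=C(O[Si](C)(C)C)/C1=C\C=C\CCCC(=O)OC | intermediate
23 | methyl (5E,7Z,14Z)-10-chloro-9-oxo-12-[(triethylsilyl)oxy]prosta-5,7,14-trien-1-oate, 12R, C10 epimers | CCCCC/C=C\C[C@@]1(O[Si](CC)(CC)CC)CC(Cl)C(=O)/C1=C\C=C\CCCC(=O)OC | intermediate
24 | lithium C9–C10 enolate of 23 | CCCCC/C=C\C[C@@]1(O[Si](CC)(CC)CC)CC(Cl)=C(O[Li])/C1=C\C=C\CCCC(=O)OC | intermediate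
25 | methyl (5E,7Z,14Z)-10-chloro-9-oxo-10-(phenylselanyl)-12-[(triethylsilyl)oxy]prosta-5,7,14-trien-1-oate, 12R, C10 epimers | CCCCC/C=C\C[C@@]1(O[Si](CC)(CC)CC)CC(Cl)([Se]c2ccccc2)C(=O)/C1=C\C=C\CCCC(=O)OC | intermediate
26 | selenoxide of 25 | CCCCC/C=C\C[C@@]1(O[Si](CC)(CC)CC)CC(Cl)([Se](=O)c2ccccc2)C(=O)/C1=C\C=C\CCCC(=O)OC | intermediate
27 | methyl (5E,7Z,12R,14Z)-10-chloro-9-oxo-12-[(triethylsilyl)oxy]prosta-5,7,10,14-tetraen-1-oate | CCCCC/C=C\C[C@@]1(O[Si](CC)(CC)CC)C=C(Cl)C(=O)/C1=C\C=C\CCCC(=O)OC | intermediate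
28 | methyl (5E,7Z,12R,14Z)-10-chloro-12-hydroxy-9-oxoprosta-5,7,10,14-tetraen-1-oate | CCCCC/C=C\C[C@@]1(O)C=C(Cl)C(=O)/C1=C\C=C\CCCC(=O)OC | target

**Step count**
Total: 16 steps. Longest linear sequence: 13 steps (1, 2, 3, 6, 7, 9, 10, 11, 12, 13, 14, 15, 16).

**Steps most likely to fail**

Step 11. The two groups on the C12 ketone both begin with CH2, so enantioface discrimination by the ligand may be poor, and with a bulky ligand hydrosilylation of the ketone or oligomerization of the enyne may outrun the cyclization. The fallback moves stereocontrol from the catalyst to a removable chiral ketal and uses a small, highly active achiral phosphine. It sets out from ynone 3 and comes back at ketone 20.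
- Ketalization of 3 with (1R,2R)-1,2-diphenylethane-1,2-diol (p-TsOH, benzene, Dean–Stark) would give (4R,5R)-2-(2-chloroethyl)-4,5-diphenyl-2-[(trimethylsilyl)ethynyl]-1,3-dioxolane F1, and NaI in acetone the iodide (4R,5R)-2-(2-iodoethyl)-4,5-diphenyl-2-[(trimethylsilyl)ethynyl]-1,3-dioxolane F2.
- Alkylation of lithiated dithiane 11 with F2 would give 2-[(2Z)-oct-2-en-1-yl]-2-(2-{(4R,5R)-4,5-diphenyl-2-[(trimethylsilyl)ethynyl]-1,3-dioxolan-2-yl}ethyl)-1,3-dithiane F3, and K2CO3 in MeOH the terminal alkyne 2-{2-[(4R,5R)-2-ethynyl-4,5-diphenyl-1,3-dioxolan-2-yl]ethyl}-2-[(2Z)-oct-2-en-1-yl]-1,3-dithiane F4.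
- Sonogashira coupling with 16 would give methyl (5E)-8-[(4R,5R)-2-(2-{2-[(2Z)-oct-2-en-1-yl]-1,3-dithian-2-yl}ethyl)-4,5-diphenyl-1,3-dioxolan-2-yl]oct-5-en-7-ynoate F5, and MeI with CaCO3 the ketone methyl (5E,14Z)-9,9-[(1R,2R)-1,2-diphenylethylenedioxy]-12-oxoicosa-5,14-dien-7-ynoate F6.
- Cyclization of F6 with Ni(cod)2, PBu3 and Et3SiH would give the two C12 epimers, now diastereomers and separable by chromatography: methyl (5E,7Z,14Z)-9,9-[(1R,2R)-1,2-diphenylethylenedioxy]-12-[(triethylsilyl)oxy]prosta-5,7,14-trien-1-oate with C12 as in 19 F7 and its C12 epimer F8.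
- Hydrolysis of F7 (PPTS, aqueous acetone) would give 20 and return the diol.

Step 14. The lithium enolate of the α-chloro ketone may decompose or be selenenylated on oxygen, and phenylselenolate formed in side reactions may add reversibly to the dienone and erode the 7Z geometry. The fallback introduces the alkene before the chlorine and uses no selenium. It sets out from ketone 20, through silyl enol ether 22, and comes back at 27.
- Saegusa–Ito dehydrogenation of 22 with Pd(OAc)2 in MeCN would give the cross-conjugated dienone methyl (5E,7Z,12R,14Z)-9-oxo-12-[(triethylsilyl)oxy]prosta-5,7,10,14-tetraen-1-oate F9.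
- Nucleophilic epoxidation (t-BuOOH, DBU, CH2Cl2, 0 °C) at the less substituted endocyclic C10=C11 enone would give methyl (5E,7Z,14Z)-10,11-epoxy-9-oxo-12-[(triethylsilyl)oxy]prosta-5,7,14-trien-1-oate F10.
- Dry HCl in CH2Cl2 at −20 °C would open the epoxide with chloride at C10 (C11 is shielded by the quaternary C12), and the chlorohydrin would lose water across C10–C11 to give 27.

Step 10. During thioacetal cleavage the freed β,γ-unsaturated ketone may slip into conjugation, or the hindered 2,2-dialkyl dithiane may hydrolyse too slowly for the enyne and ketal to survive the prolonged exposure. The fallback uses no thioacetal and reveals the ketone by a neutral alcohol oxidation as the last operation before the key step. It sets out from iodide 5 and comes back at 18.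
- Copper-catalysed coupling of 5 with CH2=CHMgBr (CuI cat., THF) would give 2-(but-3-en-1-yl)-2-[(trimethylsilyl)ethynyl]-1,3-dioxolane F11, and mCPBA with NaHCO3 the racemic epoxide 2-[2-(oxiran-2-yl)ethyl]-2-[(trimethylsilyl)ethynyl]-1,3-dioxolane F12.
- Lithium di[(1Z)-hept-1-en-1-yl]cuprate F13, made by carbocupration of acetylene with lithium dipentylcuprate (C5H11)2CuLi, would open F12 at the terminal carbon to give (5Z)-1-{2-[(trimethylsilyl)ethynyl]-1,3-dioxolan-2-yl}undec-5-en-3-ol F14.
- K2CO3 in MeOH would give (5Z)-1-(2-ethynyl-1,3-dioxolan-2-yl)undec-5-en-3-ol F15, and Sonogashira coupling with 16 would give methyl (5E,14Z)-9,9-(ethylenedioxy)-12-hydroxyicosa-5,14-dien-7-ynoate F16.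
- Oxidation of F16 with Dess–Martin periodinane buffered by NaHCO3 would give 18.

**Further compounds**
F1 | step 11 | (4R,5R)-2-(2-chloroethyl)-4,5-diphenyl-2-[(trimethylsilyl)ethynyl]-1,3-dioxolane | ClCCC1(C#C[Si](C)(C)C)O[C@H](c2ccccc2)[C@@H](c2ccccc2)O1
F2 | step 11 | (4R,5R)-2-(2-iodoethyl)-4,5-diphenyl-2-[(trimethylsilyl)ethynyl]-1,3-dioxolane | ICCC1(C#C[Si](C)(C)C)O[C@H](c2ccccc2)[C@@H](c2ccccc2)O1
F3 | step 11 | 2-[(2Z)-oct-2-en-1-yl]-2-(2-{(4R,5R)-4,5-diphenyl-2-[(trimethylsilyl)ethynyl]-1,3-dioxolan-2-yl}ethyl)-1,3-dithiane | CCCCC/C=C\CC1(CCC2(C#C[Si](C)(C)C)O[C@H](c3ccccc3)[C@@H](c3ccccc3)O2)SCCCS1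
F4 | step 11 | 2-{2-[(4R,5R)-2-ethynyl-4,5-diphenyl-1,3-dioxolan-2-yl]ethyl}-2-[(2Z)-oct-2-en-1-yl]-1,3-dithiane | CCCCC/C=C\CC1(CCC2(C#C)O[C@H](c3ccccc3)[C@@H](c3ccccc3)O2)SCCCS1
F5 | step 11 | methyl (5E)-8-[(4R,5R)-2-(2-{2-[(2Z)-oct-2-en-1-yl]-1,3-dithian-2-yl}ethyl)-4,5-diphenyl-1,3-dioxolan-2-yl]oct-5-en-7-ynoate | CCCCC/C=C\CC1(CCC2(C#C/C=C/CCCC(=O)OC)O[C@H](c3ccccc3)[C@@H](c3ccccc3)O2)SCCCS1
F6 | step 11 | methyl (5E,14Z)-9,9-[(1R,2R)-1,2-diphenylethylenedioxy]-12-oxoicosa-5,14-dien-7-ynoate | CCCCC/C=C\CC(=O)CCC1(C#C/C=C/CCCC(=O)OC)O[C@H](c2ccccc2)[C@@H](c2ccccc2)O1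
F7 | step 11 | methyl (5E,7Z,14Z)-9,9-[(1R,2R)-1,2-diphenylethylenedioxy]-12-[(triethylsilyl)oxy]prosta-5,7,14-trien-1-oate, C12 as in 19 | CCCCC/C=C\C[C@@]1(O[Si](CC)(CC)CC)CCC2(O[C@H](c3ccccc3)[C@@H](c3ccccc3)O2)/C1=C\C=C\CCCC(=O)OC
F8 | step 11 | C12 epimer of F7 | CCCCC/C=C\C[C@]1(O[Si](CC)(CC)CC)CCC2(O[C@H](c3ccccc3)[C@@H](c3ccccc3)O2)/C1=C\C=C\CCCC(=O)OC
F9 | step 14 | methyl (5E,7Z,12R,14Z)-9-oxo-12-[(triethylsilyl)oxy]prosta-5,7,10,14-tetraen-1-oate | CCCCC/C=C\C[C@@]1(O[Si](CC)(CC)CC)C=CC(=O)/C1=C\C=C\CCCC(=O)OC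
F10 | step 14 | methyl (5E,7Z,14Z)-10,11-epoxy-9-oxo-12-[(triethylsilyl)oxy]prosta-5,7,14-trien-1-oate, epoxide face not defined | CCCCC/C=C\C[C@@]1(O[Si](CC)(CC)CC)C2OC2C(=O)/C1=C\C=C\CCCC(=O)OC
F11 | step 10 | 2-(but-3-en-1-yl)-2-[(trimethylsilyl)ethynyl]-1,3-dioxolane | C=CCCC1(OCCO1)C#C[Si](C)(C)C
F12 | step 10 | 2-[2-(oxiran-2-yl)ethyl]-2-[(trimethylsilyl)ethynyl]-1,3-dioxolane, racemic | C[Si](C)(C)C#CC1(CCC2CO2)OCCO1
F13 | step 10 | lithium di[(1Z)-hept-1-en-1-yl]cuprate | [Li+].CCCCC/C=C\[Cu-]/C=C\CCCCC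
F14 | step 10 | (5Z)-1-{2-[(trimethylsilyl)ethynyl]-1,3-dioxolan-2-yl}undec-5-en-3-ol, racemic | CCCCC/C=C\CC(O)CCC1(OCCO1)C#C[Si](C)(C)C
F15 | step 10 | (5Z)-1-(2-ethynyl-1,3-dioxolan-2-yl)undec-5-en-3-ol, racemic | CCCCC/C=C\CC(O)CCC1(OCCO1)C#C
F16 | step 10 | methyl (5E,14Z)-9,9-(ethylenedioxy)-12-hydroxyicosa-5,14-dien-7-ynoate, racemic | CCCCC/C=C\CC(O)CCC1(OCCO1)C#C/C=C/CCCC(=O)OC
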